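**Strategy.** Ring B is a fully substituted resorcinol whose formyl carbons on C3 and C5 flank the C4 hydroxyl. This C3–C4(OH)–C5 triad is a masked 3-oxopentanedioate, and C6(CH3)–C1(CO2R)–C2(OH) a masked acetylmalonate. A single base-mediated (3+3) condensation of dimethyl 3-oxopentanedioate with a 1-methoxyethylidene malonate bearing one methyl and one tert-butyl ester forms the C5–C6 and C2–C3 bonds and delivers ring B with all six substituents, the depside carboxyl already differentiated as its tert-butyl ester. Ring A comes from methyl atrarate by C5 methylation; acylation of its free 4-OH and late methylation of the chelated 2-OH complete the depside.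

Key step: step 3

Remarks on the chemistry (assumptions):
- Ring A of the target carries three C-methyl groups and a methoxy group next to the ester. Methyl atrarate therefore has to gain one C-methyl (at C5, steps 8–9) and one O-methyl (at O2, step 11).
- Enol ether 4 is drawn as the E isomer. An E/Z mixture is assumed to serve equally, because the alkene geometry is erased in step 3.
- Compound 3 is drawn as its keto tautomer. Intermediates 6 and 13 are written without stereodescriptors (configurationally labile or racemic). The target has no stereocentre.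

**Route**

Step 1
Reactants: 1 tert-butyl methyl malonate; 2 acetyl chloride
Product: 3 1-tert-butyl 3-methyl 2-acetylpropanedioate
Conditions: MgCl2, Et3N, MeCN, 0 °C → rt; cold 1 M HCl work-up
Reagents that add atoms: none
Why: MgCl2/Et3N soft enolisation and C-acylation of a malonate by an acid chloride is standard, the chelated product is not acylated again, and the tert-butyl ester tolerates the brief cold acidic work-up.

Step 2
Reactants: 3 1-tert-butyl 3-methyl 2-acetylpropanedioate
Product: 4 1-tert-butyl 3-methyl (2E)-2-(1-methoxyethylidene)propanedioate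
Conditions: Me3SiCHN2, i-Pr2NEt (cat.), MeCN/MeOH, 0 °C → rt
Reagents that add atoms: (trimethylsilyl)diazomethane, C[Si](C)(C)C=[N+]=[N-]
Why: The acidic, strongly enolised tricarbonyl protonates the diazoalkane and is methylated on the enol oxygen (diazomethane-type O-methylation of a β-dicarbonyl enol), leaving both esters untouched.

Step 3
Reactants: 4 1-tert-butyl 3-methyl (2E)-2-(1-methoxyethylidene)propanedioate; 5 dimethyl 3-oxopentanedioate
Product: 7 1-tert-butyl 3,5-dimethyl 2,4-dihydroxy-6-methylbenzene-1,3,5-tricarboxylate, via acyclic addition–elimination adduct 6 (not isolated)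
Conditions: NaOMe (2.5 equiv), MeOH/THF, 0 °C → 50 °C; then 1 M HCl
Reagents that add atoms: none
Why: Methoxide converts 5 into its enolate, whose α-carbon adds to the methoxy-bearing alkene carbon of 4 and expels methoxide (addition–elimination on a vinylogous carbonate), giving 6 as a delocalised dienolate in which the alkene geometry is mobile. The second α-carbon of the oxoglutarate unit then acylates on the methyl ester of the malonate terminus (Dieckmann condensation, 6-exo-trig, closing ring B through the C2–C3 bond), and the cyclohexadienedione tautomerises to the resorcinol, which is held as its phenoxide until the acid quench. The closest known reaction type is the alkoxide-mediated condensation of dialkyl 3-oxoglutarates with alkoxymethylene malonates to 2,4-dihydroxybenzene-1,3,5-tricarboxylates. No stereocentre is formed. The step needs C-acylation in preference to O-acylation and closure on the methyl ester in preference to the tert-butyl ester: reversible methoxide conditions reopen any pyranone until irreversible aromatisation drains the equilibrium, and the bulk and poor leaving-group ability of tert-butoxide shield the tert-butyl ester.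

Step 4
Reactants: 7 1-tert-butyl 3,5-dimethyl 2,4-dihydroxy-6-methylbenzene-1,3,5-tricarboxylate
Product: 8 1-tert-butyl 3,5-dimethyl 2,4-bis(benzyloxy)-6-methylbenzene-1,3,5-tricarboxylate
Conditions: BnBr, K2CO3, DMF, 60 °C
Reagents that add atoms: benzyl bromide, BrCc1ccccc1
Why: Williamson O-alkylation of the two acidic, carbonyl-flanked phenols should proceed in a polar aprotic solvent with gentle heating, and C-benzylation is impossible because every ring carbon is substituted.

Step 5
Reactants: 8 1-tert-butyl 3,5-dimethyl 2,4-bis(benzyloxy)-6-methylbenzene-1,3,5-tricarboxylate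
Product: 9 tert-butyl 2,4-bis(benzyloxy)-3,5-bis(hydroxymethyl)-6-methylbenzoate
Conditions: i-Bu2AlH (DIBAL-H, 5 equiv), CH2Cl2, −78 → 0 °C; aq potassium sodium tartrate
Reagents that add atoms: none
Why: Chemoselective hydride reduction of the two methyl esters to primary alcohols, the tert-butyl ester being protected at low temperature by its bulky alkoxy group and its position between a benzyloxy and a methyl substituent.

Step 6
Reactants: 9 tert-butyl 2,4-bis(benzyloxy)-3,5-bis(hydroxymethyl)-6-methylbenzoate
Product: 10 tert-butyl 2,4-bis(benzyloxy)-3,5-diformyl-6-methylbenzoate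
Conditions: MnO2 (activated, excess), CH2Cl2, rt
Reagents that add atoms: none
Why: Activated MnO2 oxidises benzylic alcohols to aldehydes without over-oxidation and leaves the benzyl ethers and the tert-butyl ester alone.

Step 7
Reactants: 10 tert-butyl 2,4-bis(benzyloxy)-3,5-diformyl-6-methylbenzoate
Product: 11 2,4-bis(benzyloxy)-3,5-diformyl-6-methylbenzoic acid
Conditions: CF3CO2H/CH2Cl2 (1:4), 0 °C → rt
Reagents that add atoms: none
Why: Acidolysis of a tert-butyl ester by alkyl–oxygen cleavage is insensitive to steric shielding of the carbonyl and should be faster than any loss of the benzyl aryl ethers under these dilute, cold conditions.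

Step 8
Reactants: 12 methyl 2,4-dihydroxy-3,6-dimethylbenzoate (methyl atrarate)
Product: 14 methyl 5-formyl-2,4-dihydroxy-3,6-dimethylbenzoate, via chloro(methoxy)methyl arene 13 (not isolated)
Conditions: Cl2CHOMe, TiCl4, CH2Cl2, 0 °C → rt; then ice/1 M HCl
Reagents that add atoms: dichloromethyl methyl ether, COC(Cl)Cl; water, O
Why: Rieche formylation attacks the only unsubstituted ring carbon, C5, which is ortho to the 4-OH and para to the 2-OH, and the α-chloro ether is hydrolysed to the aldehyde on work-up.

Step 9
Reactants: 14 methyl 5-formyl-2,4-dihydroxy-3,6-dimethylbenzoate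
Product: 15 methyl 2,4-dihydroxy-3,5,6-trimethylbenzoate
Conditions: Et3SiH (3 equiv), CF3CO2H, CH2Cl2, 0 °C → rt
Reagents that add atoms: none
Why: Ionic hydrogenation reduces an aryl aldehyde bearing ortho and para hydroxyl groups to the methyl group through the hydroxy-stabilised benzylic cation, and the methyl ester is inert to silane/acid.

Step 10
Reactants: 11 2,4-bis(benzyloxy)-3,5-diformyl-6-methylbenzoic acid; 15 methyl 2,4-dihydroxy-3,5,6-trimethylbenzoate
Product: 17 methyl 4-{[2,4-bis(benzyloxy)-3,5-diformyl-6-methylbenzoyl]oxy}-2-hydroxy-3,5,6-trimethylbenzoate, via mixed trifluoroacetic anhydride 16 (not isolated)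
Conditions: (CF3CO)2O, toluene, rt; then aq NaHCO3
Reagents that add atoms: none
Why: Depside formation by the trifluoroacetic anhydride method activates the hindered acid as an acylium-like mixed anhydride that acylates the non-chelated 4-OH of 15, the 2-OH being deactivated by its hydrogen bond to the ester carbonyl and C-acylation being excluded because both rings are fully substituted.

Step 11
Reactants: 17 methyl 4-{[2,4-bis(benzyloxy)-3,5-diformyl-6-methylbenzoyl]oxy}-2-hydroxy-3,5,6-trimethylbenzoate
Product: 18 methyl 4-{[2,4-bis(benzyloxy)-3,5-diformyl-6-methylbenzoyl]oxy}-2-methoxy-3,5,6-trimethylbenzoate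
Conditions: MeI, K2CO3, DMF, rt
Reagents that add atoms: iodomethane, CI
Why: Williamson O-methylation of the single remaining phenol under mild carbonate conditions, with the depside ester shielded by four ortho substituents and the aldehydes not enolisable.

Step 12
Reactants: 18 methyl 4-{[2,4-bis(benzyloxy)-3,5-diformyl-6-methylbenzoyl]oxy}-2-methoxy-3,5,6-trimethylbenzoate
Product: 19 methyl 4-[(3,5-diformyl-2,4-dihydroxy-6-methylbenzoyl)oxy]-2-methoxy-3,5,6-trimethylbenzoate (target)
Conditions: BCl3, C6HMe5, CH2Cl2, −78 °C; MeOH quench at −78 °C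
Reagents that add atoms: none
Why: Lewis-acid cleavage of aryl benzyl ethers by BCl3 with pentamethylbenzene as cation scavenger is accelerated by chelation to the ortho formyl groups, so at −78 °C the ring A methyl ether, the methyl ester and the depside link should survive.

**Compound list**

1 | tert-butyl methyl malonate (1-tert-butyl 3-methyl propanedioate) | COC(=O)CC(=O)OC(C)(C)C | starting material
2 | acetyl chloride | CC(Cl)=O | starting material
3 | 1-tert-butyl 3-methyl 2-acetylpropanedioate (keto form drawn) | CC(=O)C(C(=O)OC)C(=O)OC(C)(C)C | intermediate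
4 | 1-tert-butyl 3-methyl (2E)-2-(1-methoxyethylidene)propanedioate (OMe cis to CO2Me) | CO/C(C)=C(\C(=O)OC)C(=O)OC(C)(C)C | intermediate
5 | dimethyl 3-oxopentanedioate | COC(=O)CC(=O)CC(=O)OC | starting material
6 | 1-tert-butyl 1,3,5-trimethyl 2-methyl-4-oxopent-1-ene-1,1,3,5-tetracarboxylate (labile CH and alkene geometry, no descriptors) | COC(=O)CC(=O)C(C(=O)OC)C(C)=C(C(=O)OC)C(=O)OC(C)(C)C | intermediate (not isolated)
7 | 1-tert-butyl 3,5-dimethyl 2,4-dihydroxy-6-methylbenzene-1,3,5-tricarboxylate | CC(C)(C)OC(=O)c1c(C)c(C(=O)OC)c(O)c(C(=O)OC)c1O | intermediate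
8 | 1-tert-butyl 3,5-dimethyl 2,4-bis(benzyloxy)-6-methylbenzene-1,3,5-tricarboxylate | CC(C)(C)OC(=O)c1c(C)c(C(=O)OC)c(OCc2ccccc2)c(C(=O)OC)c1OCc3ccccc3 | intermediate
9 | tert-butyl 2,4-bis(benzyloxy)-3,5-bis(hydroxymethyl)-6-methylbenzoate | CC(C)(C)OC(=O)c1c(C)c(CO)c(OCc2ccccc2)c(CO)c1OCc3ccccc3 | intermediate
10 | tert-butyl 2,4-bis(benzyloxy)-3,5-diformyl-6-methylbenzoate | CC(C)(C)OC(=O)c1c(C)c(C=O)c(OCc2ccccc2)c(C=O)c1OCc3ccccc3 | intermediate
11 | 2,4-bis(benzyloxy)-3,5-diformyl-6-methylbenzoic acid | OC(=O)c1c(C)c(C=O)c(OCc2ccccc2)c(C=O)c1OCc3ccccc3 | intermediate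
12 | methyl 2,4-dihydroxy-3,6-dimethylbenzoate (methyl atrarate) | COC(=O)c1c(C)cc(O)c(C)c1O | starting material
13 | methyl 5-[chloro(methoxy)methyl]-2,4-dihydroxy-3,6-dimethylbenzoate (racemic, titanium-bound) | COC(=O)c1c(C)c(C(Cl)OC)c(O)c(C)c1O | intermediate (not isolated)
14 | methyl 5-formyl-2,4-dihydroxy-3,6-dimethylbenzoate | COC(=O)c1c(C)c(C=O)c(O)c(C)c1O | intermediate
15 | methyl 2,4-dihydroxy-3,5,6-trimethylbenzoate | COC(=O)c1c(C)c(C)c(O)c(C)c1O | intermediate
16 | 2,4-bis(benzyloxy)-3,5-diformyl-6-methylbenzoic trifluoroacetic anhydride | O=C(OC(=O)C(F)(F)F)c1c(C)c(C=O)c(OCc2ccccc2)c(C=O)c1OCc3ccccc3 | intermediate (not isolated)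
17 | methyl 4-{[2,4-bis(benzyloxy)-3,5-diformyl-6-methylbenzoyl]oxy}-2-hydroxy-3,5,6-trimethylbenzoate | COC(=O)c1c(C)c(C)c(OC(=O)c2c(C)c(C=O)c(OCc3ccccc3)c(C=O)c2OCc4ccccc4)c(C)c1O | intermediate
18 | methyl 4-{[2,4-bis(benzyloxy)-3,5-diformyl-6-methylbenzoyl]oxy}-2-methoxy-3,5,6-trimethylbenzoate | COC(=O)c1c(C)c(C)c(OC(=O)c2c(C)c(C=O)c(OCc3ccccc3)c(C=O)c2OCc4ccccc4)c(C)c1OC | intermediate
19 | methyl 4-[(3,5-diformyl-2,4-dihydroxy-6-methylbenzoyl)oxy]-2-methoxy-3,5,6-trimethylbenzoate | COC(=O)c1c(C)c(C)c(OC(=O)c2c(C)c(C=O)c(O)c(C=O)c2O)c(C)c1OC | target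

**Step count and risk**

Total: 12 steps. Longest linear sequence: 10 steps (steps 1–7, then 10–12). The ring A branch (steps 8–9) joins at step 10.

Steps most likely to fail:

1. Step 3 (key annulation). The enolate of 5 may add only sluggishly to the tetrasubstituted enol ether, whose allylic methyl group can be deprotonated unproductively. Ring closure may also take place through the enolate oxygen or through the allylic methyl carbanion, and prolonged exposure to methoxide could methanolyse the tert-butyl ester before cyclisation. The fallback builds ring B by a different annulation that leaves C1 open and installs the carboxyl afterwards. It sets out from 5, which with methyl but-2-ynoate (NaH, THF, 0 °C → reflux; Michael addition followed by Dieckmann closure on the ynoate ester) should give dimethyl 2,4-dihydroxy-6-methylbenzene-1,3-dicarboxylate F1. Rieche formylation at the single free ring position (Cl2CHOMe, TiCl4, CH2Cl2) would give dimethyl 5-formyl-2,4-dihydroxy-6-methylbenzene-1,3-dicarboxylate F2. Lindgren–Pinnick oxidation (NaClO2, NaH2PO4, 2-methylbut-2-ene, t-BuOH/H2O) would give 2,4-dihydroxy-3,5-bis(methoxycarbonyl)-6-methylbenzoic acid F3. Esterification of the carboxyl with tert-butyl 2,2,2-trichloroacetimidate (CH2Cl2/cyclohexane, rt, no added acid, so that the chelated phenols stay free) comes back to the route at 7.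

2. Step 10 (depside coupling). Acyl transfer from a di-ortho-substituted acyl donor to a phenol flanked by two methyl groups may be slow, so that trifluoroacetylation of the phenol or acylation at the other hydroxyl competes. The fallback differentiates the two ring A hydroxyls before coupling and replaces the mixed anhydride by an acid chloride met by a phenoxide. It sets out from 15 and 11. Benzylation of the non-chelated 4-OH of 15 (BnBr, K2CO3, acetone, reflux) would give methyl 4-(benzyloxy)-2-hydroxy-3,5,6-trimethylbenzoate F4. Methylation of the chelated 2-OH (MeI, K2CO3, DMF) would give methyl 4-(benzyloxy)-2-methoxy-3,5,6-trimethylbenzoate F5, and hydrogenolysis (H2, Pd/C, EtOAc) methyl 4-hydroxy-2-methoxy-3,5,6-trimethylbenzoate F6. Acid 11 would be converted with (COCl)2 and catalytic DMF in CH2Cl2 into 2,4-bis(benzyloxy)-3,5-diformyl-6-methylbenzoyl chloride F7. Acylation of the sodium phenoxide of F6 (NaH, THF, 0 → 50 °C) with F7 comes back to the route at 18 and makes step 11 unnecessary.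

3. Step 5 (chemoselective reduction). Hydride may also attack the tert-butyl ester, or reduction of the two hindered methyl esters may stall before both reach the alcohol stage. The fallback changes the order of operations so that the depside carboxyl is protected as its carboxylate during the reduction. It sets out from 8, which with CF3CO2H/CH2Cl2 would give 2,4-bis(benzyloxy)-3,5-bis(methoxycarbonyl)-6-methylbenzoic acid F8. LiBH4 (THF, MeOH, 50 °C), which reduces esters but not lithium carboxylates, would then give 2,4-bis(benzyloxy)-3,5-bis(hydroxymethyl)-6-methylbenzoic acid F9; neither hydroxymethyl group is ortho to the carboxyl, so no lactone can form. Oxidation with activated MnO2 comes back to the route at 11, bypassing steps 6 and 7.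

**Further compounds**

F1 | step 3 | dimethyl 2,4-dihydroxy-6-methylbenzene-1,3-dicarboxylate | COC(=O)c1c(C)cc(O)c(C(=O)OC)c1O
F2 | step 3 | dimethyl 5-formyl-2,4-dihydroxy-6-methylbenzene-1,3-dicarboxylate | COC(=O)c1c(C)c(C=O)c(O)c(C(=O)OC)c1O
F3 | step 3 | 2,4-dihydroxy-3,5-bis(methoxycarbonyl)-6-methylbenzoic acid | OC(=O)c1c(C)c(C(=O)OC)c(O)c(C(=O)OC)c1O
F4 | step 10 | methyl 4-(benzyloxy)-2-hydroxy-3,5,6-trimethylbenzoate | COC(=O)c1c(C)c(C)c(OCc2ccccc2)c(C)c1O
F5 | step 10 | methyl 4-(benzyloxy)-2-methoxy-3,5,6-trimethylbenzoate | COC(=O)c1c(C)c(C)c(OCc2ccccc2)c(C)c1OC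
F6 | step 10 | methyl 4-hydroxy-2-methoxy-3,5,6-trimethylbenzoate | COC(=O)c1c(C)c(C)c(O)c(C)c1OC
F7 | step 10 | 2,4-bis(benzyloxy)-3,5-diformyl-6-methylbenzoyl chloride | O=C(Cl)c1c(C)c(C=O)c(OCc2ccccc2)c(C=O)c1OCc3ccccc3
F8 | step 5 | 2,4-bis(benzyloxy)-3,5-bis(methoxycarbonyl)-6-methylbenzoic acid | OC(=O)c1c(C)c(C(=O)OC)c(OCc2ccccc2)c(C(=O)OC)c1OCc3ccccc3
F9 | step 5 | 2,4-bis(benzyloxy)-3,5-bis(hydroxymethyl)-6-methylbenzoic acid | OC(=O)c1c(C)c(CO)c(OCc2ccccc2)c(CO)c1OCc3ccccc3
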